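Its constants were set for the occasion; the rest is arithmetic.

**Bench note**

The easy step comes first. At the charge, X turns into J at 42.0 min⁻¹, which is faster than J is spent on E at 3.80 min⁻¹. So we take J as being in quasi-steady state.

    X + Q ⇌ J + G (K1 = 2.7, k1 = 42 M⁻¹ min⁻¹)
    E + J → D + X (k2 = 1.9 M⁻¹ min⁻¹)
    D + J ⇌ Z + J, rate k3*[D]*[J] forward; the back reaction follows from the equilibrium constant (K3 = 0.70, k3 = 0.57 M⁻¹ min⁻¹)
    L ⇌ D, rate k4*(cs4 - [D]) while solid is left; crystals form when [D] > cs4 (cs4 = 32 mM, k4 = 20 min⁻¹)

E 2.0 M; Q 2.00 M; X 90 mM; time 15 min; volume of the second phase over the first 2.0

- what is said of D includes L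
- in the second phase: Q, G; everything else is in the first
- charges count per volume of the first phase; a concentration in a rate is the amount of a species over the volume of its own phase; every rate counts per litre of the first phase
- L is a solid; its amount is given per volume of the solution
- run time (flask): 15 min

- amount of D and L together at 15 min, in percent of the E charged
- concentration of D in solution at 15 min, in percent of saturation

E and Q are charged alike, so we follow one number, f, for the fraction of either left, and we set aside the Q that went to make J. The catalyst then divides as

cJ/(cX + cJ) = f/(α + βf), with α = 0.370 and β = 0.720.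

E is lost at the rate constant of its step times cE times cJ. Integrating that from the start gives

τ = α(1/f − 1) + β ln(1/f).

Our clock reading is τ = 2.56, the rate constant of the E step times the charged catalyst times the time.

At f = 20.0% the right side gives 2.64, more than τ. So f must be larger, and one correction step gives f = 20.6%.

When you come at 15 min, expect 79.4% of the E gone to D, L and Z. Z takes little: per unit of J its rate is 0.0182 min⁻¹ against 0.782 min⁻¹ for E. D and L together will stand a little lower.

E is then used at 0.0279 M min⁻¹. Dissolved D stands above 32 mM by that rate over 20 min⁻¹, which is 104% of saturation.

Do not top up E or Q. Our one f is reckoned for the matched charges, 2.0 M of E and 2.00 M of Q.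

The forecast gives 77.8% and 104.4%, on the ground that “Crystals hold dissolved D near 32 mM”.

The flask gives 77.9% and 104%, with E at 21.5% against our f of 20.6%. The neighbour flask has 0.36 M of X, with the time held, so its clock reads 10.3. At f = 5.00% the right side gives 9.19, less than that reading. The same correction step gives f = 4.34% for the neighbour flask. The neighbour flask gives 93.1%, with Q at 4.1% and E at 5.9%.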